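The ring is numbered C1 = fusion CH bonded to lactone Cα, C2 = fusion OCH, then C3=C4(Me), C5, C6(OAc), C7=C8(Me), C9, C10(OAc), C11=C12(Me), C13, C14. The target is 1R,2S,6S,10S, has three E ring alkenes and a trans-fused lactone.
First cut: the acetates go back to TBS ethers, and the five-membered lactone is cut at O–C2 and Cα–C1. C2 is allylic to C3=C4, so C1–C2–C3–C4 of the 14-membered carbocycle is a latent 1,3-diene and Cα–C(=O)–O is 2-bromoacrylic acid. The two are joined by one Pd-catalysed [3+2] heteroannulation.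
Second cut: the (1Z,3E)-diene comes from a macrocyclic 1,3-enyne by syn semi-reduction, and the 14-membered ring of that enyne is cut at C2–C3 (Sonogashira).
Third cut: the open chain is cut at C5–C6 (propargylation, with the C4 methyl from carboalumination), at C9–C10 (vinylogous aldol) and at C12–C13 (carbocupration).
Forward order: the chain is grown from the C2/C1/C14 end to C3, the carbocycle is closed, the alkyne is reduced, the lactone ring is made last on the intact carbocycle, and TBS is then exchanged for acetate.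
Stereochemistry: C10 and C6 come from one chiral Lewis-base/SiCl4 catalyst, and the E alkenes from syn carbometalations and the vinylogous aldol. C1 comes from the chiral bisphosphine on Pd, and C2 is relayed from C1 by syn carbopalladation and anti carboxylate attack on the Z alkene.

Key step: step 15

Assumption: the (R,R)-bisphosphoramide·SiCl4 catalyst is taken to expose the Re face of conjugated aldehydes, so its (S,S)-antipode is written for Si-face attack; if this sense is the opposite, the antipodal ligand is used and nothing else changes. BINAP for the key step is defined as the enantiomer that sets C1 as R.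

Step 1
Reactants: 1 4-bromo-1-(trimethylsilyl)but-1-yne; 2 ethyl but-2-ynoate
Product: 5 ethyl (2E)-3-methyl-7-(trimethylsilyl)hept-2-en-6-ynoate, via Grignard reagent 3 (not isolated), via organocopper reagent 4 (not isolated)
Conditions: Mg, THF, rt; CuBr·SMe2, THF, −78 to −40 °C; 2, −78 °C; aq NH4Cl
Reagents that add atoms: none
Why: Syn carbocupration of a 2-alkynoate places the alkyl group on C12 and copper on C11 on the same side at −78 °C, so protonation should give only the E enoate, while the silyl cap keeps the alkyne terminus inert.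

Step 2
Reactants: 5 ethyl (2E)-3-methyl-7-(trimethylsilyl)hept-2-en-6-ynoate
Product: 6 (2E)-3-methyl-7-(trimethylsilyl)hept-2-en-6-yn-1-ol
Conditions: DIBAL-H (2.3 equiv), CH2Cl2, −78 °C; aq Rochelle salt
Reagents that add atoms: none
Why: DIBAL-H 1,2-reduction of an α,β-unsaturated ester to the allylic alcohol leaves the silylalkyne and the alkene geometry untouched at −78 °C.

Step 3
Reactants: 6 (2E)-3-methyl-7-(trimethylsilyl)hept-2-en-6-yn-1-ol
Product: 7 (2E)-3-methyl-7-(trimethylsilyl)hept-2-en-6-ynal
Conditions: activated MnO2, CH2Cl2, rt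
Reagents that add atoms: none
Why: MnO2 oxidation is selective for the allylic alcohol and is neutral, so the E alkene should not isomerise.

Step 4
Reactants: 8 methyl 3-methylbut-2-enoate
Product: 10 tert-butyl[(1-methoxy-3-methylbuta-1,3-dien-1-yl)oxy]dimethylsilane, via lithium dienolate 9 (not isolated)
Conditions: LDA, THF/DMPU, −78 °C; TBSCl, −78 °C to rt
Reagents that add atoms: tert-butyldimethylsilyl chloride, CC(C)(C)[Si](C)(C)Cl
Why: Kinetic γ-deprotonation of the senecioate and O-silylation of the extended enolate (silyl ketene acetal formation) give the vinylogous nucleophile, whose ketene acetal geometry is of no consequence.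

Step 5
Reactants: 7 (2E)-3-methyl-7-(trimethylsilyl)hept-2-en-6-ynal; 10 tert-butyl[(1-methoxy-3-methylbuta-1,3-dien-1-yl)oxy]dimethylsilane
Product: 11 methyl (2E,5S,6E)-5-hydroxy-3,7-dimethyl-11-(trimethylsilyl)undeca-2,6-dien-10-ynoate
Conditions: SiCl4 (1.1 equiv), (S,S)-bisphosphoramide from N,N'-dimethyl-1,1'-binaphthyl-2,2'-diamine with a pentane-1,5-diyl linker (5 mol %), i-Pr2NEt (10 mol %), CH2Cl2, −78 °C; aq NaHCO3
Reagents that add atoms: none
Why: In this catalytic enantioselective vinylogous Mukaiyama aldol reaction the aldehyde bound to the chiral trichlorosilyl cation is attacked on its Si face by the unhindered γ-CH2 of 10 through an open transition state, which should set C10 as S and the new C7=C8 enoate as E (a Z isomer would lactonise and be removed by chromatography).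

Step 6
Reactants: 11 methyl (2E,5S,6E)-5-hydroxy-3,7-dimethyl-11-(trimethylsilyl)undeca-2,6-dien-10-ynoate
Product: 12 methyl (2E,5S,6E)-5-[(tert-butyldimethylsilyl)oxy]-3,7-dimethyl-11-(trimethylsilyl)undeca-2,6-dien-10-ynoate
Conditions: TBSCl, imidazole, DMF, rt
Reagents that add atoms: tert-butyldimethylsilyl chloride, CC(C)(C)[Si](C)(C)Cl
Why: Standard silylation of a secondary allylic alcohol installs a group that survives the later hydride, organoaluminium, Pd and Ag reagents and, unlike an allylic acetate, is not ionised by Pd(0).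

Step 7
Reactants: 12 methyl (2E,5S,6E)-5-[(tert-butyldimethylsilyl)oxy]-3,7-dimethyl-11-(trimethylsilyl)undeca-2,6-dien-10-ynoate
Product: 13 (2E,5S,6E)-5-[(tert-butyldimethylsilyl)oxy]-3,7-dimethyl-11-(trimethylsilyl)undeca-2,6-dien-10-yn-1-ol
Conditions: DIBAL-H (2.3 equiv), CH2Cl2, −78 °C; aq Rochelle salt
Reagents that add atoms: none
Why: DIBAL-H 1,2-reduction of the enoate proceeds as in step 2 and does not affect the silyl ether or the C10 centre.

Step 8
Reactants: 13 (2E,5S,6E)-5-[(tert-butyldimethylsilyl)oxy]-3,7-dimethyl-11-(trimethylsilyl)undeca-2,6-dien-10-yn-1-ol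
Product: 14 (2E,5S,6E)-5-[(tert-butyldimethylsilyl)oxy]-3,7-dimethyl-11-(trimethylsilyl)undeca-2,6-dien-10-ynal
Conditions: activated MnO2, CH2Cl2, rt
Reagents that add atoms: none
Why: MnO2 oxidises only the primary allylic alcohol and keeps the E geometry of C7=C8.

Step 9
Reactants: 14 (2E,5S,6E)-5-[(tert-butyldimethylsilyl)oxy]-3,7-dimethyl-11-(trimethylsilyl)undeca-2,6-dien-10-ynal; 15 tributyl(propa-1,2-dien-1-yl)stannane
Product: 16 (4S,5E,8S,9E)-8-[(tert-butyldimethylsilyl)oxy]-6,10-dimethyl-14-(trimethylsilyl)tetradeca-5,9-diene-1,13-diyn-4-ol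
Conditions: SiCl4 (1.1 equiv), the same (S,S)-bisphosphoramide (5 mol %), CH2Cl2, −78 °C; aq NaHCO3
Reagents that add atoms: none
Why: Catalytic enantioselective propargylation (SE2' addition of an allenylstannane) with the same chiral silicon Lewis acid should again attack the Si face and set C6 as S under catalyst control, because C10 is too remote (1,5) to interfere.

Step 10
Reactants: 16 (4S,5E,8S,9E)-8-[(tert-butyldimethylsilyl)oxy]-6,10-dimethyl-14-(trimethylsilyl)tetradeca-5,9-diene-1,13-diyn-4-ol
Product: 17 (4S,5E,8S,9E)-4,8-bis[(tert-butyldimethylsilyl)oxy]-6,10-dimethyl-14-(trimethylsilyl)tetradeca-5,9-diene-1,13-diyne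
Conditions: TBSCl, imidazole, DMF, rt
Reagents that add atoms: tert-butyldimethylsilyl chloride, CC(C)(C)[Si](C)(C)Cl
Why: Standard silylation protects the second allylic alcohol for the same reasons as in step 6.

Step 11
Reactants: 17 (4S,5E,8S,9E)-4,8-bis[(tert-butyldimethylsilyl)oxy]-6,10-dimethyl-14-(trimethylsilyl)tetradeca-5,9-diene-1,13-diyne
Product: 19 (1E,4S,5E,8S,9E)-4,8-bis[(tert-butyldimethylsilyl)oxy]-1-iodo-2,6,10-trimethyl-14-(trimethylsilyl)tetradeca-1,5,9-trien-13-yne, via alkenylalane 18 (not isolated)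
Conditions: Me3Al (3 equiv), Cp2ZrCl2 (25 mol %), CH2Cl2, 0 °C to rt; I2, THF, −30 °C
Reagents that add atoms: trimethylaluminium, C[Al](C)C; iodine, II
Why: Negishi Zr-catalysed carboalumination adds Me (to C4) and Al (to C3) syn across the terminal alkyne and iodinolysis proceeds with retention, which gives the E iodide, while the silyl-capped alkyne and the trisubstituted alkenes react far more slowly.

Step 12
Reactants: 19 (1E,4S,5E,8S,9E)-4,8-bis[(tert-butyldimethylsilyl)oxy]-1-iodo-2,6,10-trimethyl-14-(trimethylsilyl)tetradeca-1,5,9-trien-13-yne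
Product: 20 (1E,4S,5E,8S,9E)-4,8-bis[(tert-butyldimethylsilyl)oxy]-1-iodo-2,6,10-trimethyltetradeca-1,5,9-trien-13-yne
Conditions: K2CO3 (cat.), MeOH/THF, rt
Reagents that add atoms: none
Why: Base-catalysed methanolysis cleaves the alkynyl C–Si bond selectively over the two TBS ethers and does not harm the alkenyl iodide.

Step 13
Reactants: 20 (1E,4S,5E,8S,9E)-4,8-bis[(tert-butyldimethylsilyl)oxy]-1-iodo-2,6,10-trimethyltetradeca-1,5,9-trien-13-yne
Product: 21 (3E,6S,7E,10S,11E)-6,10-bis[(tert-butyldimethylsilyl)oxy]-4,8,12-trimethylcyclotetradeca-3,7,11-trien-1-yne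
Conditions: Pd(PPh3)4 (15 mol %), CuI (30 mol %), i-Pr2NH, degassed THF, 1 mM, slow addition, rt
Reagents that add atoms: none
Why: Intramolecular Sonogashira coupling under high dilution forms C2–C3 and closes the 14-membered ring with retention of the E geometry of the alkenyl iodide.

Step 14
Reactants: 21 (3E,6S,7E,10S,11E)-6,10-bis[(tert-butyldimethylsilyl)oxy]-4,8,12-trimethylcyclotetradeca-3,7,11-trien-1-yne
Product: 22 (1Z,3E,6S,7E,10S,11E)-6,10-bis[(tert-butyldimethylsilyl)oxy]-4,8,12-trimethylcyclotetradeca-1,3,7,11-tetraene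
Conditions: Zn(Cu/Ag), THF/MeOH/H2O, 40 °C
Reagents that add atoms: none
Why: In the Boland reduction activated zinc delivers two hydrogens syn to the conjugated alkyne only, which should give the Z C1=C2 alkene without touching the isolated alkenes or over-reducing the diene.

Step 15
Reactants: 22 (1Z,3E,6S,7E,10S,11E)-6,10-bis[(tert-butyldimethylsilyl)oxy]-4,8,12-trimethylcyclotetradeca-1,3,7,11-tetraene; 23 2-bromoprop-2-enoic acid
Product: 25 bis-TBS ether of the target 6,10-diol, that is the (1R,2S,3E,6S,7E,10S,11E) trans-fused α-methylene-γ-butyrolactone on C1/C2 of the carbocycle, via allylpalladium carboxylate 24 (not isolated)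
Conditions: Pd2(dba)3·CHCl3 (5 mol %), BINAP (12 mol %, using the enantiomer that gives the 1R,2S lactone), Ag2CO3 (2 equiv), BHT (trace), 1,4-dioxane, 50 °C, slow addition of 23 (2.5 equiv)
Reagents that add atoms: none
Why: Proposed new method: oxidative addition of Pd(0)/BINAP into the C–Br bond of 23 and bromide abstraction by Ag+ should give a cationic 1-carboxyvinyl-Pd(II) species that inserts syn into C1=C2 of 22 with C–C bond formation at C1, giving the η3-allyl complex 24 (C2–C3–C4), which the pendant carboxylate attacks at C2 on the face anti to Pd to release 25 and Pd(0). The closest known reaction types are the Larock-type Pd-catalysed heteroannulation of 1,3-dienes with α-haloacrylic acids or o-halophenols and the asymmetric Heck insertion/π-allyl capture cascade with BINAP; new here are the macrocyclic 1,4,4-trisubstituted diene, the demand for net anti addition and ligand control of the diene face. The only ring closed is the five-membered lactone, by 5-exo attack of O on the allyl terminus C2 (the seven-membered alternative at the fully substituted C4 is disfavoured), and C5 stays syn on the allyl unit so that C3=C4 emerges E. C1 (R) is fixed in the insertion by the chiral bisphosphine, which has to direct Cα to the Si face of C1 over the weak bias of the remote C6 and C10 silyloxy centres, and C2 (S) follows from C1 because syn carbopalladation plus anti C–O formation on a Z alkene is a net anti addition and hence gives the trans fusion, the chelating ligand leaving no site on the cationic allyl complex for an inner-sphere syn delivery. Chemoselectivity rests on the diene being the only alkene that can give a stabilised π-allyl (the isolated trisubstituted C7=C8 and C11=C12 do not insert intermolecularly), regioselectivity rests on C1 being the only unhindered CH terminus, and the silyl ethers in place of allylic acetates deny Pd(0) a competing ionisation. The Z,E geometry also disfavours the s-cis conformer, which should suppress a background Diels–Alder reaction with 23.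

Step 16
Reactants: 25 bis-TBS ether of the target 6,10-diol
Product: 26 (1R,2S,3E,6S,7E,10S,11E)-6,10-diol, that is the target with OH in place of both OAc groups
Conditions: HF·pyridine, pyridine, THF, 0 °C to rt
Reagents that add atoms: none
Why: Fluoride-driven silyl ether cleavage in a pyridine-buffered medium avoids both base-triggered conjugate addition to the α-methylene lactone and acid ionisation of the allylic alcohols, so no stereocentre is touched.

Step 17
Reactants: 26 (1R,2S,3E,6S,7E,10S,11E)-6,10-diol
Product: 27 target CID11069750, the 6,10-diacetate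
Conditions: Ac2O, pyridine, DMAP (cat.), CH2Cl2, 0 °C to rt
Reagents that add atoms: acetic anhydride, CC(=O)OC(C)=O
Why: DMAP-catalysed O-acylation of the two secondary allylic alcohols proceeds with retention at C6 and C10 and is compatible with the α-methylene lactone.

Compound list
1 | 4-bromo-1-(trimethylsilyl)but-1-yne | C[Si](C)(C)C#CCCBr | starting material
2 | ethyl but-2-ynoate | CC#CC(=O)OCC | starting material
3 | [4-(trimethylsilyl)but-3-yn-1-yl]magnesium bromide | C[Si](C)(C)C#CCC[Mg]Br | intermediate
4 | [4-(trimethylsilyl)but-3-yn-1-yl]copper(I), drawn without MgBr2/SMe2 | C[Si](C)(C)C#CCC[Cu] | intermediate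
5 | ethyl (2E)-3-methyl-7-(trimethylsilyl)hept-2-en-6-ynoate | CCOC(=O)/C=C(\C)CCC#C[Si](C)(C)C | intermediate
6 | (2E)-3-methyl-7-(trimethylsilyl)hept-2-en-6-yn-1-ol | OC/C=C(\C)CCC#C[Si](C)(C)C | intermediate
7 | (2E)-3-methyl-7-(trimethylsilyl)hept-2-en-6-ynal | O=C/C=C(\C)CCC#C[Si](C)(C)C | intermediate
8 | methyl 3-methylbut-2-enoate | COC(=O)C=C(C)C | starting material
9 | lithium 1-methoxy-3-methylbuta-1,3-dien-1-olate | C=C(C)C=C(OC)[O-].[Li+] | intermediate
10 | tert-butyl[(1-methoxy-3-methylbuta-1,3-dien-1-yl)oxy]dimethylsilane (ketene acetal geometry not defined) | C=C(C)C=C(OC)O[Si](C)(C)C(C)(C)C | intermediate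
11 | methyl (2E,5S,6E)-5-hydroxy-3,7-dimethyl-11-(trimethylsilyl)undeca-2,6-dien-10-ynoate | COC(=O)/C=C(\C)C[C@H](O)/C=C(\C)CCC#C[Si](C)(C)C | intermediate
12 | methyl (2E,5S,6E)-5-[(tert-butyldimethylsilyl)oxy]-3,7-dimethyl-11-(trimethylsilyl)undeca-2,6-dien-10-ynoate | COC(=O)/C=C(\C)C[C@H](O[Si](C)(C)C(C)(C)C)/C=C(\C)CCC#C[Si](C)(C)C | intermediate
13 | (2E,5S,6E)-5-[(tert-butyldimethylsilyl)oxy]-3,7-dimethyl-11-(trimethylsilyl)undeca-2,6-dien-10-yn-1-ol | OC/C=C(\C)C[C@H](O[Si](C)(C)C(C)(C)C)/C=C(\C)CCC#C[Si](C)(C)C | intermediate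
14 | (2E,5S,6E)-5-[(tert-butyldimethylsilyl)oxy]-3,7-dimethyl-11-(trimethylsilyl)undeca-2,6-dien-10-ynal | O=C/C=C(\C)C[C@H](O[Si](C)(C)C(C)(C)C)/C=C(\C)CCC#C[Si](C)(C)C | intermediate
15 | tributyl(propa-1,2-dien-1-yl)stannane | C=C=C[Sn](CCCC)(CCCC)CCCC | starting material
16 | (4S,5E,8S,9E)-8-[(tert-butyldimethylsilyl)oxy]-6,10-dimethyl-14-(trimethylsilyl)tetradeca-5,9-diene-1,13-diyn-4-ol | C#CC[C@H](O)/C=C(\C)C[C@H](O[Si](C)(C)C(C)(C)C)/C=C(\C)CCC#C[Si](C)(C)C | intermediate
17 | (4S,5E,8S,9E)-4,8-bis[(tert-butyldimethylsilyl)oxy]-6,10-dimethyl-14-(trimethylsilyl)tetradeca-5,9-diene-1,13-diyne | C#CC[C@H](O[Si](C)(C)C(C)(C)C)/C=C(\C)C[C@H](O[Si](C)(C)C(C)(C)C)/C=C(\C)CCC#C[Si](C)(C)C | intermediate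
18 | (E)-alkenyl(dimethyl)alane from 17 (AlMe2 on C3, new methyl on C4) | C[Al](C)/C=C(\C)C[C@H](O[Si](C)(C)C(C)(C)C)/C=C(\C)C[C@H](O[Si](C)(C)C(C)(C)C)/C=C(\C)CCC#C[Si](C)(C)C | intermediate
19 | (1E,4S,5E,8S,9E)-4,8-bis[(tert-butyldimethylsilyl)oxy]-1-iodo-2,6,10-trimethyl-14-(trimethylsilyl)tetradeca-1,5,9-trien-13-yne | I/C=C(\C)C[C@H](O[Si](C)(C)C(C)(C)C)/C=C(\C)C[C@H](O[Si](C)(C)C(C)(C)C)/C=C(\C)CCC#C[Si](C)(C)C | intermediate
20 | (1E,4S,5E,8S,9E)-4,8-bis[(tert-butyldimethylsilyl)oxy]-1-iodo-2,6,10-trimethyltetradeca-1,5,9-trien-13-yne | I/C=C(\C)C[C@H](O[Si](C)(C)C(C)(C)C)/C=C(\C)C[C@H](O[Si](C)(C)C(C)(C)C)/C=C(\C)CCC#C | intermediate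
21 | (3E,6S,7E,10S,11E)-6,10-bis[(tert-butyldimethylsilyl)oxy]-4,8,12-trimethylcyclotetradeca-3,7,11-trien-1-yne | C1C#C/C=C(\C)C[C@H](O[Si](C)(C)C(C)(C)C)/C=C(\C)C[C@H](O[Si](C)(C)C(C)(C)C)/C=C(\C)C1 | intermediate
22 | (1Z,3E,6S,7E,10S,11E)-6,10-bis[(tert-butyldimethylsilyl)oxy]-4,8,12-trimethylcyclotetradeca-1,3,7,11-tetraene | C1/C=C\C=C(/C)C[C@H](O[Si](C)(C)C(C)(C)C)/C=C(\C)C[C@H](O[Si](C)(C)C(C)(C)C)/C=C(\C)C1 | intermediate
23 | 2-bromoprop-2-enoic acid | C=C(Br)C(=O)O | starting material
24 | allylpalladium carboxylate (C2–C4 allyl drawn in its η1 form at C2, BINAP omitted; 1-carboxylatovinyl group on C1 on the same face as Pd) | [Pd+][C@@H]1/C=C(\C)C[C@H](O[Si](C)(C)C(C)(C)C)/C=C(\C)C[C@H](O[Si](C)(C)C(C)(C)C)/C=C(\C)CC[C@@H]1C(=C)C(=O)[O-] | intermediate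
25 | bis-TBS ether of the target diol (1R,2S,6S,10S; trans-fused α-methylene lactone) | C=C1C(=O)O[C@H]2/C=C(\C)C[C@H](O[Si](C)(C)C(C)(C)C)/C=C(\C)C[C@H](O[Si](C)(C)C(C)(C)C)/C=C(\C)CC[C@H]12 | intermediate
26 | 6,10-diol (1R,2S,6S,10S) | C=C1C(=O)O[C@H]2/C=C(\C)C[C@H](O)/C=C(\C)C[C@H](O)/C=C(\C)CC[C@H]12 | intermediate
27 | CID11069750, 6,10-diacetate (1R,2S,6S,10S) | C=C1C(=O)O[C@H]2/C=C(\C)C[C@H](OC(C)=O)/C=C(\C)C[C@H](OC(C)=O)/C=C(\C)CC[C@H]12 | target

Total step count: 17. Longest linear sequence: 16 (steps 1–3 and 5–17; step 4 is a one-step side branch).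

Steps most likely to fail

Step 15.
- Migratory insertion at an internal diene terminus may be slow enough for self-coupling or polymerisation of the bromoacrylate to consume the reagent.
- Inner-sphere C–O bond formation, or inversion of the allyl complex by Pd(0), may erode the trans fusion.
- The ligand may not override the facial bias of the macrocycle.

The fallback uses known radical–polar chemistry. It sets out from 22 and returns at 25. A Mn(III)-based oxidative lactone annulation with potassium methyl malonate (Mn(OAc)3·2H2O, AcOH, rt) adds the malonyl radical to C1. The resulting allyl radical is oxidised, and the carboxylate closes on C2 in the kinetically preferred trans sense to give the α-methoxycarbonyl lactone F1. Saponification (LiOH, THF/H2O, then mild acid to re-close the lactone) gives the α-carboxy lactone F2. Decarboxylative Mannich methylenation (aq HCHO, Et2NH, then NaOAc/AcOH) gives 25. The diene face is then chosen by the substrate alone, and the unwanted trans diastereomer would have to be removed by chromatography.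

Step 13. Oligomerisation and oxidative alkyne dimerisation may outrun an irreversible ring closure in which the Pd acetylide must reach across the whole chain. The fallback closes the ring at C1≡C2 by a reversible reaction. It sets out from 19 and returns at 21.
- Intermolecular Sonogashira coupling of 19 with propyne (PdCl2(PPh3)2, CuI, i-Pr2NH, THF) gives the propynyl enyne F3.
- K2CO3/MeOH removes the silyl cap to give the terminal alkyne F4.
- n-BuLi and then MeI give the bis(methyl-capped) diyne F5.
- Ring-closing alkyne metathesis (molybdenum alkylidyne tris(triphenylsilanolate) catalyst, 5 Å molecular sieves, toluene, 80 °C, high dilution) expels but-2-yne and gives 21. Oligomers are recycled to the ring because the reaction is reversible.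

Step 5. The β,β-disubstituted enal may bind poorly to the silicon Lewis acid. This would slow turnover, let an unselective background pathway lower the facial selectivity, and erode the E geometry of the new enoate. The fallback builds the same enoate by alkyne carbometalation. It sets out from 7 and returns at 12.
- Propargylboration of 7 with allenylboronic acid pinacol ester, catalysed by a chiral phosphoric acid (closed six-membered transition state, catalyst antipode chosen for S), gives the homopropargylic alcohol F6.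
- TBSCl/imidazole gives its TBS ether F7.
- Negishi carboalumination (Me3Al, Cp2ZrCl2) gives the alkenylalane F8.
- F8 is trapped with methyl chloroformate to give 12 with the E geometry fixed by syn addition.

Further compounds
F1 | step 15 | α-methoxycarbonyl trans-lactone, bis-TBS ether (Cα not defined) | COC(=O)C1C(=O)O[C@H]2/C=C(\C)C[C@H](O[Si](C)(C)C(C)(C)C)/C=C(\C)C[C@H](O[Si](C)(C)C(C)(C)C)/C=C(\C)CC[C@H]12
F2 | step 15 | α-carboxy trans-lactone, bis-TBS ether (Cα not defined) | OC(=O)C1C(=O)O[C@H]2/C=C(\C)C[C@H](O[Si](C)(C)C(C)(C)C)/C=C(\C)C[C@H](O[Si](C)(C)C(C)(C)C)/C=C(\C)CC[C@H]12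
F3 | step 13 | propynyl enyne from 19 (prop-1-ynyl in place of iodine, TMS alkyne kept) | CC#C/C=C(\C)C[C@H](O[Si](C)(C)C(C)(C)C)/C=C(\C)C[C@H](O[Si](C)(C)C(C)(C)C)/C=C(\C)CCC#C[Si](C)(C)C
F4 | step 13 | terminal alkyne from F3 | CC#C/C=C(\C)C[C@H](O[Si](C)(C)C(C)(C)C)/C=C(\C)C[C@H](O[Si](C)(C)C(C)(C)C)/C=C(\C)CCC#C
F5 | step 13 | bis(methyl-capped) diyne | CC#C/C=C(\C)C[C@H](O[Si](C)(C)C(C)(C)C)/C=C(\C)C[C@H](O[Si](C)(C)C(C)(C)C)/C=C(\C)CCC#CC
F6 | step 5 | (4S,5E)-6-methyl-10-(trimethylsilyl)dec-5-ene-1,9-diyn-4-ol | C#CC[C@H](O)/C=C(\C)CCC#C[Si](C)(C)C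
F7 | step 5 | TBS ether of F6 | C#CC[C@H](O[Si](C)(C)C(C)(C)C)/C=C(\C)CCC#C[Si](C)(C)C
F8 | step 5 | (E)-alkenyl(dimethyl)alane from F7 | C[Al](C)/C=C(\C)C[C@H](O[Si](C)(C)C(C)(C)C)/C=C(\C)CCC#C[Si](C)(C)C
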